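## Structural features

The target (C32H40O8) is a dimer of two isobutyryl-phloroglucinol units held together by a single CH2 group. Ring A is the dearomatized half, an enolized cyclohexane-1,3,5-trione written as a cyclohexa-2,5-dien-1-one: C1 carbonyl, C2 isobutyryl, C3 and C5 enol hydroxyls, C4 quaternary (methyl and prenyl), C6 carrying the bridge. Ring B is aromatic, with phenols at C5 and C7 and an isobutyryl group at C8, and is fused through C4a/C8a to ring C, a 2,2-dimethyl-2H-pyran whose oxygen sits next to the acyl-bearing carbon; the bridge ends on C6 of ring B, between the two phenols. The only stereocentre is the all-carbon quaternary C4 of ring A, which has no stereogenic neighbour and is stereogenic only because its two flanking enol carbons differ one bond further out (acyl at C2, bridge at C6). Fragile groups are the prenyl and chromene double bonds (acid, electrophiles, hydrogenation), the acidic, chelating β-triketone enols, and the methylene bridge, which can be exchanged by retro-Michael processes under base and heat. The real difficulties are absolute control at a quaternary carbon whose substituents differ only remotely, the regiochemistry of ring C (which phenol oxygen closes the pyran), and an unsymmetrical one-carbon coupling without symmetric dimers. The key step uses the fact that ring A without its C2 acyl group and C6 bridge is a mirror-symmetric 4-methyl-4-prenyl trione, whose enol oxygens on C3 and C5 are enantiotopic and each placed for six-membered ring closure onto the tertiary carbon of the prenyl C=C.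

## Logic of the disconnections

**Bridge.** 21 is cut at both C–C bonds of the bridging CH2 (ring A C6–CH2 and CH2–ring B C6), giving 11, 18 and a one-carbon electrophile at the formaldehyde level. The CH2 joins the two most nucleophilic carbons of the molecule, so these bonds form most easily and can be made last. The gain is a chiral C16 half and an achiral C15 half, each with exactly one free nucleophilic carbon. The forward step must fix the carbon on 11 first (as 19, then 20) so that no symmetric dimer can form, under conditions mild enough for both alkenes.

**Temporary ring.** 11 is traced back to 10 by tying the enol oxygen on the bridge-side flank to the tertiary prenyl carbon and placing bromine on the neighbouring carbon; the forward step breaks O1–C2 and C3–Br of 10. This ring is what keeps the two flanks of the quaternary carbon different while the acyl group is installed. The gain is that the stereocentre is referred back to a ring closure on a symmetric molecule. The forward reductive elimination must be clean and must leave the acyl-trione untouched.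

**Acyl group.** 10 is cut at the C6–C(=O) bond to give 8 and an isobutyryl donor. In 8 the only doubly activated CH2 lies on the flank remote from the enol ether, so the acyl group can only go to the correct side. The gain is that the group that makes ring A chiral becomes a simple reagent. The forward step must give C- and not O-acylation, at C6 and not C8, without Lewis acid (which could reopen the bromo ether and scramble the quaternary centre).

**Key cut.** 8 is cut at O1–C2 and C3–Br to give 6 and 7. This removes all chirality: 6 is achiral and mirror-symmetric. The forward step must choose between two enantiotopic enol oxygens and must send the bromine to the alkene and not to the enol carbons.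

**Ring A carbocycle.** 6 is cut at both bonds from its C5 carbonyl carbon (C4–C5 and C5–C6) to give 3 and 4, by way of 5. The central carbonyl is a carbonate-level carbon between two methyl-ketone α-carbons. The gain is an acyclic, symmetric diketone. The double Claisen condensation must outrun retro-Claisen cleavage of the non-enolizable 1,3-diketone.

**Prenyl group.** 3 is cut at the bond between the quaternary carbon and the prenyl CH2 to give 1 and 2. This is a standard enolate alkylation; it must go on carbon and at the primary end of the allyl system.

**Ring C.** 18 is first traced to 17 (phenol O–CH2OMe bond), and 17 is cut at C4a–C4 and O1–C2 to give 14 and 15, by way of 16. Ring C is the product of an enal annulation; with the oxygen para to the acyl group blocked in 14, only the acyl-flanked oxygen stands next to the reacting carbon, so the pyran oxygen must end up beside the acyl-bearing carbon. The forward steps need selective protection of one hydroxyl out of three and a deprotection that the chromene tolerates.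

**Ring B substituents.** 14 is cut at the aryl O–CH2 bond to give 13, and 13 at the aryl–acyl bond to give 12 and an isobutyryl donor. Both are standard; the demand is monofunctionalization of a symmetric, very reactive arene.

## Other disconnections considered

Alternatives 1 and 3 concern ring C only and could be combined with the chosen key step; alternative 2 competes with it directly for the stereocentre.

**Alternative 1:** The cut removes ring C at once (aryl C8a–O1, C4a–C4 and O1–C2), leading back to silyl aryl triflate A1 and 15.
- Forward key step: fluoride-induced 1,2-elimination of A1 would release an aryne flanked on one side by a methoxymethoxy group. The carbonyl oxygen of 15 should add to the aryne carbon remote from that group; the [2+2] adduct should open and close again by oxa-6π electrocyclization to chromene A2.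
- In its favour: the position of the pyran oxygen is set by a bond-forming event (aryne polarization), not by a protecting group. The bridge carbon is already present as a silyloxymethyl group, so a defined benzylic electrophile would make the bridge.
- Against it here: A1 is a pentasubstituted benzene that needs several steps. A2 still lacks the 8-isobutyryl group, which must be put in between two oxygens by metalation and acylation, and it carries three protecting groups to remove beside the chromene. Enals can also react with arynes by ene or [4+2] paths.
- Comparison: on regiocontrol of ring C and on control of hetero- against homo-coupling it is the equal or the better of the chosen plan. On step economy it is clearly longer (estimated at eight or more operations to a coupling-ready ring B, against four). It uses a high-energy intermediate where the chosen plan uses a condensation, and it does nothing for the quaternary stereocentre.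

**Alternative 2:** The cut is the ring A bond between the acyl-bearing carbon and the carbonyl carbon beside the quaternary carbon, leading to acyclic triketo ester A3 with the stereocentre already in place.
- Forward key step: the polyanion of A3 would attack its own ester with the methylene next to the isobutyryl ketone (Claisen/Dieckmann-type closure) to give monomer A4, which is identical with 11.
- In its favour: the acyl group and the free ring CH are different from the start, so no temporary ring and no separate acylation are needed. The stereocentre would be set on a small α-methyl β-keto ester by a known reaction class (catalytic asymmetric allylation or phase-transfer alkylation).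
- Against it here: chain extension of a hindered α-quaternary β-keto ester by polyanion chemistry is laborious. Lactonization to a pyranone and retro-Claisen fragmentation at the quaternary carbon compete with the carbon cyclization. Asymmetric prenylation of an acyclic α-methyl β-keto ester faces linear/branched and selectivity problems.
- Comparison: in methodological certainty of the asymmetric step it is the better of the two, since the chosen key step has no direct precedent. Structurally both converge on the same monomer and share the end game. In step economy the chosen plan is expected to be shorter (five steps to 11 from bulk chemicals), and it takes its chirality from an achiral two-step substrate.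

**Alternative 3:** The cut is again C4a–C4 and O1–C2 of ring C, but made on the complete dimer, leading to bridged dimer A5 (from 11 and 14) and 15.
- Forward key step: the single free arene carbon of A5 would condense with 15; dehydration and oxa-6π closure by the acyl-flanked oxygen would give A6, the 5-O-methoxymethyl ether of 21, to be deprotected last.
- In its favour: it uses the same para-blocking device as the chosen ring B branch, so the regiochemistry is equally defined, and the coupling partner 14 is simpler than 18.
- Against it here: the amine-salt condensation at about 110 °C and the final acid deprotection would both be run on the full molecule, with its bridge open to retro-Michael exchange, its acidic trione and its prenyl group. 14 has two equivalent nucleophilic carbons, so double bridging is possible.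
- Comparison: in step count and in regiocontrol it is the equal of the chosen plan (protect, couple, annulate, deprotect against protect, annulate, deprotect, couple). The chosen order places heat and acid on the cheap achiral half and keeps the coupling as the last, mildest step.

Key step: step 3

Remarks on the chemistry, stated before the steps:
- Triones and acyl-triones are written as single tautomers and are taken to react through their enols or enolates; the CIP letter of the quaternary carbon follows the tautomer written, while its spatial arrangement stays the same.
- The temporary CHBr centre of 8 is formulated trans to the angular methyl, (3R,4aS). Anti opening of the bromonium ion through a chair puts bromine equatorial, and the ring fusion holds the angular methyl axial. A cis-(3S,4aS) bromo ether would need a boat-like or syn closure and is not used. The centre is erased in step 5 either way.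
- The sense of induction of the catalyst cannot be predicted with confidence; the quinidine-derived catalyst is written, and its quinine-derived pseudo-enantiomer takes its place if the opposite enantiomer of 8 should form.
- 6 is used without protecting groups, because any O-protection would remove the nucleophile of the key step or break the mirror plane; it is premixed with the catalyst so that it enters the reaction as the catalyst-bound enolate.

## Steps

Step 1
Reactants: 1 3-methylpentane-2,4-dione; 2 1-bromo-3-methylbut-2-ene (prenyl bromide)
Product: 3 3-methyl-3-(3-methylbut-2-en-1-yl)pentane-2,4-dione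
Conditions: K2CO3, acetone, reflux
Reagents that add atoms: none
Why: SN2 C-alkylation of the potassium enolate of a 2-substituted 1,3-diketone by an allylic bromide; the soft electrophile favours carbon over oxygen and attack at the primary end keeps the prenyl connectivity. The new quaternary carbon bears two identical acetyl groups and is not stereogenic.

Step 2
Reactants: 3 3-methyl-3-(3-methylbut-2-en-1-yl)pentane-2,4-dione; 4 dimethyl carbonate
Product: 6 2-methyl-2-(3-methylbut-2-en-1-yl)cyclohexane-1,3,5-trione, via methyl 4-acetyl-4,7-dimethyl-3-oxooct-6-enoate 5 (not isolated)
Conditions: NaH (4 equiv), THF, reflux; then 1 M HCl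
Reagents that add atoms: none
Why: Crossed Claisen condensation of one methyl-ketone enolate with the carbonate gives β-keto ester 5, whose ester is then attacked by the enolate of the second methyl ketone in a Dieckmann-type six-membered ring closure. The final irreversible deprotonation of the acidic trione drives the sequence; the product is mirror-symmetric.

Step 3
Reactants: 6 2-methyl-2-(3-methylbut-2-en-1-yl)cyclohexane-1,3,5-trione; 7 N-bromosuccinimide
Product: 8 (3R,4aS)-3-bromo-2,2,4a-trimethyl-3,4-dihydro-2H-chromene-5,7(4aH,6H)-dione
Conditions: quinidine 9-O-[N-(3,5-bis(trifluoromethyl)phenyl)thiocarbamate] (10 mol%), 6 premixed with the catalyst, CHCl3/toluene, −60 °C; 7 (1.0 equiv) added in portions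
Reagents that add atoms: none
Why: Proposed new method: the acidic dienol of 6 is expected to sit on the catalyst as a hydrogen-bonded ammonium enolate while the thiocarbamate sulfur takes Br+ from 7 and passes it to the prenyl alkene, whose bromonium ion is opened at the tertiary carbon, anti to bromine, by one of the two enol oxygens flanking the quaternary carbon; the closest known reaction type is the bifunctional Lewis-base/Brønsted-base-catalysed enantioselective bromoetherification, including desymmetrizing versions on alkenyl diols and bromocyclizations of alkenyl 1,3-dicarbonyl compounds, which has not been shown for the paired enol oxygens of a cyclic trione. The pyran ring closes in the 6-endo mode because the positive charge of the bromonium ion sits on the CMe2 carbon, so 5-exo attack at the secondary carbon is not expected. The quaternary carbon C4a becomes stereogenic through the choice between the two enantiotopic oxygens, which is made by the catalyst that holds the enolate. The CHBr carbon C3 is set by the alkene face that receives bromine and is tied to C4a by a chair-like transition state, in which the ring fusion keeps the angular methyl axial and the anti opening puts bromine equatorial. A given alkene face can therefore reach only one of the two oxygens through a chair (the other pairing needs a boat with a flagpole methyl–methyl contact), so one catalyst-controlled event fixes both centres and gives the trans bromo ether. The step needs chemoselectivity for the alkene over the two nucleophilic enol carbons and over a second bromination; this rests on delivery of Br+ inside the catalyst–substrate ion pair, on one equivalent of 7 added slowly at low temperature, and on the expectation that a C-bromo trione is itself a Br+ donor toward the sulfur catalyst whereas ether formation is irreversible. Carbon attack on the bromonium ion, which would give a bicyclo[3.3.1]nonane, is disfavoured because the enol oxygen lies in the ring plane within reach of the tertiary carbon and the enol carbon does not.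

Step 4
Reactants: 8 (3R,4aS)-3-bromo-2,2,4a-trimethyl-3,4-dihydro-2H-chromene-5,7(4aH,6H)-dione
Product: 10 (3R,4aS)-3-bromo-7-hydroxy-2,2,4a-trimethyl-6-(2-methylpropanoyl)-3,4-dihydro-2H-chromen-5(4aH)-one, via enol isobutyrate 9 (not isolated)
Conditions: i-PrCOCl, Et3N, CH2Cl2, 0 °C; then 4-(dimethylamino)pyridine (20 mol%), rt
Reagents that add atoms: isobutyryl chloride CC(C)C(Cl)=O
Why: O-acylation of the vinylogous acid followed by the known amine-mediated O-to-C acyl shift of 1,3-dione enol esters puts the acyl group on C6, the only carbon that carries the charge of the dione enolate (C8 does not). Basic conditions without Lewis acid avoid reopening of the bromo ether, so both stereocentres are untouched.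

Step 5
Reactants: 10 (3R,4aS)-3-bromo-7-hydroxy-2,2,4a-trimethyl-6-(2-methylpropanoyl)-3,4-dihydro-2H-chromen-5(4aH)-one
Product: 11 (4S)-3,5-dihydroxy-4-methyl-4-(3-methylbut-2-en-1-yl)-2-(2-methylpropanoyl)cyclohexa-2,5-dien-1-one
Conditions: Zn dust, AcOH, THF, rt; 1 M HCl work-up
Reagents that add atoms: none
Why: Zinc inserts into the C–Br bond and the β-oxygen leaves as a stabilized trione enolate (Boord-type reductive β-elimination), which restores the prenyl double bond and the free enol. The CHBr centre disappears and the quaternary carbon is not involved, so its configuration is kept; the two flanks now differ permanently through the acyl group.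

Step 6
Reactants: 12 benzene-1,3,5-triol (phloroglucinol)
Product: 13 2-methyl-1-(2,4,6-trihydroxyphenyl)propan-1-one
Conditions: i-PrCOCl, AlCl3, PhNO2, 0 to 60 °C; aqueous HCl
Reagents that add atoms: isobutyryl chloride CC(C)C(Cl)=O
Why: Friedel–Crafts C-acylation of the threefold-activated arene; the first acyl group deactivates and chelates the ring, so monoacylation should dominate.

Step 7
Reactants: 13 2-methyl-1-(2,4,6-trihydroxyphenyl)propan-1-one
Product: 14 1-[2,6-dihydroxy-4-(methoxymethoxy)phenyl]-2-methylpropan-1-one
Conditions: MeOCH2Cl (1.0 equiv), i-Pr2NEt (1.1 equiv), THF, 0 °C
Reagents that add atoms: chloromethyl methyl ether COCCl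
Why: The hydroxyl para to the carbonyl is the most acidic (vinylogous acid) and is not held in the intramolecular hydrogen bond, so one equivalent of base and a hard alkylating agent should etherify it first, the same site preference as in mono-O-methylation of acylphloroglucinols.

Step 8
Reactants: 14 1-[2,6-dihydroxy-4-(methoxymethoxy)phenyl]-2-methylpropan-1-one; 15 3-methylbut-2-enal
Product: 17 1-[7-hydroxy-5-(methoxymethoxy)-2,2-dimethyl-2H-chromen-8-yl]-2-methylpropan-1-one, via ortho-quinone methide 16 (not isolated)
Conditions: ethylenediammonium diacetate (10 mol%), toluene, 110 °C
Reagents that add atoms: none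
Why: Amine-salt-catalysed Knoevenagel-type condensation of 15 at one of the two equivalent free ring carbons, dehydration to 16 and oxa-6π electrocyclization. The oxygen on the other side of the reacting carbon is blocked as its methoxymethyl ether, so only the acyl-flanked oxygen can close, which fixes the pyran oxygen next to the acyl-bearing carbon.

Step 9
Reactants: 17 1-[7-hydroxy-5-(methoxymethoxy)-2,2-dimethyl-2H-chromen-8-yl]-2-methylpropan-1-one
Product: 18 1-(5,7-dihydroxy-2,2-dimethyl-2H-chromen-8-yl)-2-methylpropan-1-one
Conditions: 3 M HCl (aq), MeOH, 40 °C
Reagents that add atoms: none
Why: Acid-catalysed transacetalization of the aryl methoxymethyl ether to methanol; the mild temperature is chosen so that the styrenic chromene double bond is not protonated.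

Step 10
Reactants: 11 (4S)-3,5-dihydroxy-4-methyl-4-(3-methylbut-2-en-1-yl)-2-(2-methylpropanoyl)cyclohexa-2,5-dien-1-one; 18 1-(5,7-dihydroxy-2,2-dimethyl-2H-chromen-8-yl)-2-methylpropan-1-one
Product: 21 (4S)-6-{[5,7-dihydroxy-2,2-dimethyl-8-(2-methylpropanoyl)-2H-chromen-6-yl]methyl}-3,5-dihydroxy-4-methyl-4-(3-methylbut-2-en-1-yl)-2-(2-methylpropanoyl)cyclohexa-2,5-dien-1-one, via Mannich base 19 (not isolated), via methylene trione 20 (not isolated)
Conditions: Me2N=CH2+ I− (1.0 equiv), MeCN, 0 °C to rt; then 18 (1.1 equiv), NaOAc (1.1 equiv), 60 °C; 0.5 M HCl work-up
Reagents that add atoms: N,N-dimethylmethyleneiminium iodide C[N+](C)=C.[I-]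
Why: Mannich reaction at the only free (vinylogous acid) carbon of 11 gives 19, which loses dimethylamine by E1cB to the alkylidene trione 20; Friedel–Crafts-type Michael addition of the only free, doubly hydroxyl-activated carbon of 18 then forms the second C–C bond of the bridge. Fixing the one-carbon unit on 11 before 18 is added excludes symmetric dimers, and the quaternary stereocentre is not touched.

## Compound list

1 | 3-methylpentane-2,4-dione | CC(=O)C(C)C(C)=O | starting material
2 | 1-bromo-3-methylbut-2-ene (prenyl bromide) | CC(C)=CCBr | starting material
3 | 3-methyl-3-(3-methylbut-2-en-1-yl)pentane-2,4-dione | CC(=O)C(C)(CC=C(C)C)C(C)=O | intermediate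
4 | dimethyl carbonate | COC(=O)OC | starting material
5 | methyl 4-acetyl-4,7-dimethyl-3-oxooct-6-enoate (racemic) | COC(=O)CC(=O)C(C)(CC=C(C)C)C(C)=O | intermediate (not isolated)
6 | 2-methyl-2-(3-methylbut-2-en-1-yl)cyclohexane-1,3,5-trione (achiral) | CC(C)=CCC1(C)C(=O)CC(=O)CC1=O | intermediate
7 | N-bromosuccinimide (1-bromopyrrolidine-2,5-dione) | O=C1CCC(=O)N1Br | starting material
8 | (3R,4aS)-3-bromo-2,2,4a-trimethyl-3,4-dihydro-2H-chromene-5,7(4aH,6H)-dione (bromine trans to the angular methyl) | C[C@]12C[C@@H](Br)C(C)(C)OC1=CC(=O)CC2=O | intermediate
9 | (3R,4aS)-3-bromo-2,2,4a-trimethyl-5-oxo-3,4,4a,5-tetrahydro-2H-chromen-7-yl 2-methylpropanoate | C[C@]12C[C@@H](Br)C(C)(C)OC1=CC(OC(=O)C(C)C)=CC2=O | intermediate (not isolated)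
10 | (3R,4aS)-3-bromo-7-hydroxy-2,2,4a-trimethyl-6-(2-methylpropanoyl)-3,4-dihydro-2H-chromen-5(4aH)-one | C[C@]12C[C@@H](Br)C(C)(C)OC1=CC(O)=C(C(=O)C(C)C)C2=O | intermediate
11 | (4S)-3,5-dihydroxy-4-methyl-4-(3-methylbut-2-en-1-yl)-2-(2-methylpropanoyl)cyclohexa-2,5-dien-1-one | CC(C)=CC[C@@]1(C)C(O)=CC(=O)C(C(=O)C(C)C)=C1O | intermediate
12 | benzene-1,3,5-triol (phloroglucinol) | Oc1cc(O)cc(O)c1 | starting material
13 | 2-methyl-1-(2,4,6-trihydroxyphenyl)propan-1-one | CC(C)C(=O)c1c(O)cc(O)cc1O | intermediate
14 | 1-[2,6-dihydroxy-4-(methoxymethoxy)phenyl]-2-methylpropan-1-one | CC(C)C(=O)c1c(O)cc(OCOC)cc1O | intermediate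
15 | 3-methylbut-2-enal | CC(C)=CC=O | starting material
16 | 3-hydroxy-5-(methoxymethoxy)-6-(3-methylbut-2-en-1-ylidene)-2-(2-methylpropanoyl)cyclohexa-2,4-dien-1-one | CC(C)C(=O)C1=C(O)C=C(OCOC)C(=CC=C(C)C)C1=O | intermediate (not isolated)
17 | 1-[7-hydroxy-5-(methoxymethoxy)-2,2-dimethyl-2H-chromen-8-yl]-2-methylpropan-1-one | CC(C)C(=O)c1c(O)cc(OCOC)c2C=CC(C)(C)Oc12 | intermediate
18 | 1-(5,7-dihydroxy-2,2-dimethyl-2H-chromen-8-yl)-2-methylpropan-1-one | CC(C)C(=O)c1c(O)cc(O)c2C=CC(C)(C)Oc12 | intermediate
19 | (4S)-6-[(dimethylamino)methyl]-3,5-dihydroxy-4-methyl-4-(3-methylbut-2-en-1-yl)-2-(2-methylpropanoyl)cyclohexa-2,5-dien-1-one | CC(C)=CC[C@@]1(C)C(O)=C(CN(C)C)C(=O)C(C(=O)C(C)C)=C1O | intermediate (not isolated)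
20 | (4R)-3-hydroxy-4-methyl-6-methylidene-4-(3-methylbut-2-en-1-yl)-2-(2-methylpropanoyl)cyclohex-2-ene-1,5-dione (same spatial arrangement as 11; the letter changes with the CIP ranking) | CC(C)=CC[C@@]1(C)C(=O)C(=C)C(=O)C(C(=O)C(C)C)=C1O | intermediate (not isolated)
21 | (4S)-6-{[5,7-dihydroxy-2,2-dimethyl-8-(2-methylpropanoyl)-2H-chromen-6-yl]methyl}-3,5-dihydroxy-4-methyl-4-(3-methylbut-2-en-1-yl)-2-(2-methylpropanoyl)cyclohexa-2,5-dien-1-one | CC(C)=CC[C@@]1(C)C(O)=C(Cc2c(O)c3c(c(C(=O)C(C)C)c2O)OC(C)(C)C=C3)C(=O)C(C(=O)C(C)C)=C1O | target

## Step count and least certain steps

Total step count: 10 (five for ring A, four for ring B, one coupling). Longest linear sequence: 6 steps (steps 1, 2, 3, 4, 5 and 10).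

**Step 3 (the key step, which bears the label "Proposed new method:").** The most likely failure is poor chemoselectivity: the enol carbons of 6 are more nucleophilic than the trisubstituted alkene, so bromination at carbon may win over bromonium formation. The second risk is poor selection between the enantiotopic oxygens, because an uncatalysed background cyclization of the highly enolized, acidic substrate would give racemic 8. The fallback uses known chemistry and sets out from 6. The trione would be mono-C-acylated (isobutyryl chloride, Et3N, then 4-(dimethylamino)pyridine) to racemic 3,5-dihydroxy-4-methyl-4-(3-methylbut-2-en-1-yl)-2-(2-methylpropanoyl)cyclohexa-2,5-dien-1-one F1. F1 would be resolved by preparative chromatography on a chiral stationary phase; the (4S) enantiomer is 11 and the (4R) enantiomer F2 is set aside. The route is rejoined at 11.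

**Step 2.** The most likely failure is retro-Claisen cleavage: methoxide set free in the first condensation can add to a ketone of the non-enolizable 1,3-diketone 3 and expel an acetyl group faster than the second enolate closes the ring. Twofold carboxylation without ring closure is the other risk. The fallback sets out from 2 and builds the ring from the ester side. 2 would alkylate commercial methyl 2-methyl-3-oxobutanoate (K2CO3, acetone) to methyl 2-methyl-2-(3-methylbut-2-en-1-yl)-3-oxobutanoate F3. Soft-enolization C-acetylation of its only enolizable position (MgBr2·OEt2, i-Pr2NEt, 1-acetylbenzotriazole) would give methyl 2-methyl-2-(3-methylbut-2-en-1-yl)-3,5-dioxohexanoate F4. Its dianion (LiN(i-Pr)2, 2.2 equiv, THF, −78 °C to rt) would close onto the ester. The route is rejoined at 6.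

**Step 7.** The most likely failure is poor site selectivity or over-alkylation: the acidity difference between the three hydroxyls is modest and proton exchange is fast. The fallback sets out from 13 and drops the protecting group. 13 would be condensed directly with 15 (ethylenediammonium diacetate, toluene, 110 °C), and 18 would be separated by chromatography from its regioisomer 1-(5,7-dihydroxy-2,2-dimethyl-2H-chromen-6-yl)-2-methylpropan-1-one F5. The route is rejoined at 18, which also removes the acid deprotection of step 9, at the price of an uncontrolled isomer distribution.

**Step 10.** The most likely failure is loss of 20 before the arene carbon intercepts it, by hetero-Diels–Alder addition to the electron-rich chromene or prenyl double bonds or by self-condensation. Retro-Michael cleavage of the product under base and heat could also redistribute the bridge into symmetric dimers. The fallback sets out from 18 and reverses the roles of the partners. 18 would be aminomethylated (N,N-dimethylmethyleneiminium iodide, CH2Cl2, then NaHCO3) to 1-{6-[(dimethylamino)methyl]-5,7-dihydroxy-2,2-dimethyl-2H-chromen-8-yl}-2-methylpropan-1-one F6. Warming F6 with 11 in dioxane would generate the ring B ortho-quinone methide, which the acidic trione enol of 11 captures at carbon. The route is rejoined at 21.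

## Further compounds

F1 | step 3 | racemic 3,5-dihydroxy-4-methyl-4-(3-methylbut-2-en-1-yl)-2-(2-methylpropanoyl)cyclohexa-2,5-dien-1-one | CC(C)=CCC1(C)C(O)=CC(=O)C(C(=O)C(C)C)=C1O
F2 | step 3 | (4R)-3,5-dihydroxy-4-methyl-4-(3-methylbut-2-en-1-yl)-2-(2-methylpropanoyl)cyclohexa-2,5-dien-1-one | CC(C)=CC[C@]1(C)C(O)=CC(=O)C(C(=O)C(C)C)=C1O
F3 | step 2 | methyl 2-methyl-2-(3-methylbut-2-en-1-yl)-3-oxobutanoate (racemic) | COC(=O)C(C)(CC=C(C)C)C(C)=O
F4 | step 2 | methyl 2-methyl-2-(3-methylbut-2-en-1-yl)-3,5-dioxohexanoate (racemic) | COC(=O)C(C)(CC=C(C)C)C(=O)CC(C)=O
F5 | step 7 | 1-(5,7-dihydroxy-2,2-dimethyl-2H-chromen-6-yl)-2-methylpropan-1-one | CC(C)C(=O)c1c(O)cc2OC(C)(C)C=Cc2c1O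
F6 | step 10 | 1-{6-[(dimethylamino)methyl]-5,7-dihydroxy-2,2-dimethyl-2H-chromen-8-yl}-2-methylpropan-1-one | CC(C)C(=O)c1c(O)c(CN(C)C)c(O)c2C=CC(C)(C)Oc12
A1 | alternative 1 | 3,5-bis(methoxymethoxy)-4-{[(triisopropylsilyl)oxy]methyl}-2-(trimethylsilyl)phenyl trifluoromethanesulfonate | COCOc1cc(OS(=O)(=O)C(F)(F)F)c([Si](C)(C)C)c(OCOC)c1CO[Si](C(C)C)(C(C)C)C(C)C
A2 | alternative 1 | 5,7-bis(methoxymethoxy)-2,2-dimethyl-6-{[(triisopropylsilyl)oxy]methyl}-2H-chromene | CC1(C)C=Cc2c(OCOC)c(CO[Si](C(C)C)(C(C)C)C(C)C)c(OCOC)cc2O1
A3 | alternative 2 | methyl (2S)-2,8-dimethyl-2-(3-methylbut-2-en-1-yl)-3,5,7-trioxononanoate | COC(=O)[C@@](C)(CC=C(C)C)C(=O)CC(=O)CC(=O)C(C)C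
A4 | alternative 2 | (4S)-3,5-dihydroxy-4-methyl-4-(3-methylbut-2-en-1-yl)-2-(2-methylpropanoyl)cyclohexa-2,5-dien-1-one (identical with 11) | CC(C)=CC[C@@]1(C)C(O)=CC(=O)C(C(=O)C(C)C)=C1O
A5 | alternative 3 | (4S)-6-{[2,4-dihydroxy-6-(methoxymethoxy)-3-(2-methylpropanoyl)phenyl]methyl}-3,5-dihydroxy-4-methyl-4-(3-methylbut-2-en-1-yl)-2-(2-methylpropanoyl)cyclohexa-2,5-dien-1-one | CC(C)=CC[C@@]1(C)C(O)=C(Cc2c(OCOC)cc(O)c(C(=O)C(C)C)c2O)C(=O)C(C(=O)C(C)C)=C1O
A6 | alternative 3 | (4S)-6-{[7-hydroxy-5-(methoxymethoxy)-2,2-dimethyl-8-(2-methylpropanoyl)-2H-chromen-6-yl]methyl}-3,5-dihydroxy-4-methyl-4-(3-methylbut-2-en-1-yl)-2-(2-methylpropanoyl)cyclohexa-2,5-dien-1-one | CC(C)=CC[C@@]1(C)C(O)=C(Cc2c(OCOC)c3c(c(C(=O)C(C)C)c2O)OC(C)(C)C=C3)C(=O)C(C(=O)C(C)C)=C1O
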